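## Retrosynthetic overview

1. The strategy rests on the 2,4-disubstituted furan: aryl on C2, the side chain on C4, H on C3, and an unsubstituted C5–H next to O1. This pattern maps onto a 3-aroyl-1-alkylcyclopropene (15), in which the ring bond from the acyl-bearing carbon to the vinylic CH is broken and the ketone oxygen is joined to that CH (O1–C5 bond).
2. Target 20 comes from oxidative demethylation of dimethoxyarene 19, which comes from acylation of alcohol 17, obtained from silyl ether furan 16, the product of the isomerization of 15.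
3. Ketone 15 comes from cyclopropene Weinreb amide 12 and aryl Grignard 14; 12 comes from ester 11, the [2+1] adduct of terminal alkyne 9 and ethyl diazoacetate 10.
4. Alkyne 9 comes from the (S)-propargylic alcohol 7, made by Noyori transfer hydrogenation of ynone 6 (Weinreb amide 3 plus silylacetylide 5); this sets the only stereocenter.
5. Ring order: cyclopropene (step 6, transient), then furan (step 9); the benzene ring is bought and becomes the quinone in the last step.

Key step: step 9

Assumption: the CIP ranking at the carbinol carbon (O > alkynyl, cyclopropenyl or furyl carbon > CH2 > H) keeps the same spatial sense from 7 to 20, so the (3S)-alcohol 7 leads to the (S)-target without any inversion.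

## Route

Step 1
Reactants: 1 4-methylpent-3-enoic acid
Product: 3 N-methoxy-N,4-dimethylpent-3-enamide, via acyl imidazolide 2 (not isolated)
Conditions: CDI, CH2Cl2, rt; then MeNH(OMe)·HCl, rt
Reagents that add atoms: N,O-dimethylhydroxylamine hydrochloride, CNOC.Cl; 1,1'-carbonyldiimidazole, O=C(n1ccnc1)n1ccnc1 (imidazolyl group of intermediate 2 only)
Why: Amide coupling through the acyl imidazolide needs no added base, so the β,γ-double bond of the acid should not move into conjugation.

Step 2
Reactants: 3 N-methoxy-N,4-dimethylpent-3-enamide; 4 ethynyl(trimethyl)silane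
Product: 6 6-methyl-1-(trimethylsilyl)hept-5-en-1-yn-3-one, via lithium trimethylsilylacetylide 5 (not isolated)
Conditions: 4, n-BuLi, THF, −78 °C; then 3, −78 → 0 °C; quench into cold 1 M HCl
Reagents that add atoms: n-butyllithium, [Li]CCCC (lithium of intermediate 5 only)
Why: Weinreb ketone synthesis, in which the chelated tetrahedral adduct stops at single addition and the cold acidic quench keeps the released amine protonated so that it cannot add to the ynone or shift the skipped alkene.

Step 3
Reactants: 6 6-methyl-1-(trimethylsilyl)hept-5-en-1-yn-3-one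
Product: 7 (3S)-6-methyl-1-(trimethylsilyl)hept-5-en-1-yn-3-ol
Conditions: Ru[(S,S)-TsNCH(Ph)CH(Ph)NH](p-cymene) (1 mol%), i-PrOH, rt
Reagents that add atoms: none
Why: Noyori asymmetric transfer hydrogenation of an α,β-acetylenic ketone, in which the alkynyl group takes the place of the aryl group of acetophenone in the six-membered hydride-transfer transition state, so the (S,S)-diamine complex should give the (3S)-alcohol, and the base-free amido complex spares the acidic α-CH2.

Step 4
Reactants: 7 (3S)-6-methyl-1-(trimethylsilyl)hept-5-en-1-yn-3-ol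
Product: 8 (3S)-6-methylhept-5-en-1-yn-3-ol
Conditions: K2CO3 (0.2 equiv), MeOH, 0 °C → rt
Reagents that add atoms: none
Why: Methoxide-mediated protodesilylation of the alkynyl C–Si bond is fast and selective and does not touch the carbinol stereocenter.

Step 5
Reactants: 8 (3S)-6-methylhept-5-en-1-yn-3-ol
Product: 9 triethyl{[(3S)-6-methylhept-5-en-1-yn-3-yl]oxy}silane
Conditions: Et3SiCl, imidazole, CH2Cl2, 0 °C → rt
Reagents that add atoms: chlorotriethylsilane, CC[Si](Cl)(CC)CC
Why: Standard silylation caps the alcohol so that the carbenoid of the next step cannot insert into the O–H bond, and the triethylsilyl ether survives Grignard reagents and is later removed by fluoride without acid.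

Step 6
Reactants: 9 triethyl{[(3S)-6-methylhept-5-en-1-yn-3-yl]oxy}silane; 10 ethyl diazoacetate
Product: 11 ethyl 2-[(1S)-4-methyl-1-(triethylsilyloxy)pent-3-enyl]cycloprop-2-ene-1-carboxylate (both epimers at ring C1)
Conditions: Rh2(OAc)4 (1 mol%), CH2Cl2, rt, slow addition of 10 by syringe pump to 9 (2 equiv, excess recovered)
Reagents that add atoms: none
Why: Cyclopropenation, the [2+1] addition of the dirhodium ethoxycarbonyl carbenoid to a terminal alkyne, is the standard entry to cycloprop-2-ene-1-carboxylates; slow addition suppresses carbene dimerisation, and the unhindered alkyne terminus should be attacked in preference to the trisubstituted alkene, whose cyclopropanation is the main competing path.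

Step 7
Reactants: 11 ethyl 2-[(1S)-4-methyl-1-(triethylsilyloxy)pent-3-enyl]cycloprop-2-ene-1-carboxylate
Product: 12 N-methoxy-N-methyl-2-[(1S)-4-methyl-1-(triethylsilyloxy)pent-3-enyl]cycloprop-2-ene-1-carboxamide (both epimers at ring C1)
Conditions: MeNH(OMe)·HCl, i-PrMgCl, THF, −20 °C
Reagents that add atoms: N,O-dimethylhydroxylamine hydrochloride, CNOC.Cl
Why: Ester-to-Weinreb-amide exchange by the chloromagnesium amide is a nucleophilic acyl substitution at low temperature, and because the Grignard base is consumed by the amine salt before the ester is added, the cyclopropene C=C and its vinylic C–H should not be attacked.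

Step 8
Reactants: 12 N-methoxy-N-methyl-2-[(1S)-4-methyl-1-(triethylsilyloxy)pent-3-enyl]cycloprop-2-ene-1-carboxamide; 13 2-bromo-1,4-dimethoxybenzene
Product: 15 (2,5-dimethoxyphenyl){2-[(1S)-4-methyl-1-(triethylsilyloxy)pent-3-enyl]cycloprop-2-en-1-yl}methanone (both epimers at the acyl-bearing ring carbon), via aryl Grignard reagent 14 (not isolated)
Conditions: 13, Mg, THF, rt → reflux; then 12, THF, −20 → 0 °C; aq. NH4Cl
Reagents that add atoms: magnesium, [Mg] (in intermediate 14 only)
Why: Weinreb ketone synthesis, in which the magnesium chelate blocks over-addition, while uncatalysed carbomagnesiation of the cyclopropene is slow at or below 0 °C.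

Step 9
Reactants: 15 (2,5-dimethoxyphenyl){2-[(1S)-4-methyl-1-(triethylsilyloxy)pent-3-enyl]cycloprop-2-en-1-yl}methanone
Product: 16 2-(2,5-dimethoxyphenyl)-4-[(1S)-4-methyl-1-(triethylsilyloxy)pent-3-enyl]furan
Conditions: [Rh(CO)2Cl]2 (5 mol%), CH2Cl2, rt
Reagents that add atoms: none
Why: Monovalent rhodium inserts into the strained σ-bond between the acyl-bearing ring carbon and the vinylic CH, the bond remote from the branched silyloxyalkyl group, to give a rhodacyclobutene equivalent to the acylvinyl rhodium carbenoid Rh=CH–C(R)=CH–C(=O)Ar; the ketone oxygen then bonds to the rhodium-bound CH and the metal is released as the furan aromatises. The closest known reaction type is the transition-metal-catalysed isomerisation of 3-acylcyclopropenes to furans, for which [Rh(CO)2Cl]2 is reported to cleave the less substituted ring bond. The furan closes as a five-membered ring through O1–C5 bond formation, a 5-exo attack of the carbonyl oxygen on the metal-bound carbon (formally a 1,5-electrocyclisation of the oxapentadienyl unit). No stereocenter is created: the acyl-bearing ring carbon becomes sp2, so both epimers of 15 converge, and the (S)-carbinol carbon is not touched. The step needs cleavage of the ring bond to the vinylic CH in preference to the ring bond to the substituted vinylic carbon, which would give the 2,5-isomer; the bulk of the CH(OSiEt3) branch and the preference of the CO-ligated monovalent metal for the less hindered bond should secure it. Ring strain and aromatisation drive the reaction at room temperature, so the silyl ether and the skipped trisubstituted alkene should survive.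

Step 10
Reactants: 16 2-(2,5-dimethoxyphenyl)-4-[(1S)-4-methyl-1-(triethylsilyloxy)pent-3-enyl]furan
Product: 17 (1S)-1-[5-(2,5-dimethoxyphenyl)furan-3-yl]-4-methylpent-3-en-1-ol
Conditions: Bu4NF, THF, 0 °C; aq. NH4Cl
Reagents that add atoms: none
Why: Fluoride cleaves the Si–O bond under non-acidic conditions, which matters because the furan-3-yl carbinol can ionise in acid.

Step 11
Reactants: 17 (1S)-1-[5-(2,5-dimethoxyphenyl)furan-3-yl]-4-methylpent-3-en-1-ol; 18 3-methylbut-2-enoic acid
Product: 19 (1S)-1-[5-(2,5-dimethoxyphenyl)furan-3-yl]-4-methylpent-3-enyl 3-methylbut-2-enoate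
Conditions: DCC, DMAP (0.1 equiv), CH2Cl2, 0 °C → rt
Reagents that add atoms: none
Why: Steglich esterification with the free acid is chosen over the acid chloride with amine base, which tends to deconjugate the senecioyl unit through a vinylketene, and since the carbinol C–O bond is not broken the configuration is retained.

Step 12
Reactants: 19 (1S)-1-[5-(2,5-dimethoxyphenyl)furan-3-yl]-4-methylpent-3-enyl 3-methylbut-2-enoate
Product: 20 (1S)-1-[5-(3,6-dioxocyclohexa-1,4-dien-1-yl)furan-3-yl]-4-methylpent-3-enyl 3-methylbut-2-enoate (CNP0314322.1)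
Conditions: (NH4)2Ce(NO3)6 (2.2 equiv), MeCN/H2O, 0 °C, short reaction time
Reagents that add atoms: water, O
Why: Oxidative demethylation of a 1,4-dimethoxyarene by tetravalent cerium goes through the arene radical cation, ipso attack of water and loss of two molecules of methanol to give the 1,4-benzoquinone, and a short reaction at 0 °C with little more than two equivalents of oxidant should spare the ester and the trisubstituted alkene.

## Compound list

1 | 4-methylpent-3-enoic acid | CC(C)=CCC(=O)O | starting material
2 | 1-(imidazol-1-yl)-4-methylpent-3-en-1-one (acyl imidazolide) | CC(C)=CCC(=O)n1ccnc1 | intermediate (not isolated)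
3 | N-methoxy-N,4-dimethylpent-3-enamide | CC(C)=CCC(=O)N(C)OC | intermediate
4 | ethynyl(trimethyl)silane | C#C[Si](C)(C)C | starting material
5 | lithium (trimethylsilyl)acetylide | [Li]C#C[Si](C)(C)C | intermediate (not isolated)
6 | 6-methyl-1-(trimethylsilyl)hept-5-en-1-yn-3-one | CC(C)=CCC(=O)C#C[Si](C)(C)C | intermediate
7 | (3S)-6-methyl-1-(trimethylsilyl)hept-5-en-1-yn-3-ol | CC(C)=CC[C@H](O)C#C[Si](C)(C)C | intermediate
8 | (3S)-6-methylhept-5-en-1-yn-3-ol | CC(C)=CC[C@H](O)C#C | intermediate
9 | triethyl{[(3S)-6-methylhept-5-en-1-yn-3-yl]oxy}silane | CC(C)=CC[C@H](O[Si](CC)(CC)CC)C#C | intermediate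
10 | ethyl diazoacetate | CCOC(=O)C=[N+]=[N-] | starting material
11 | ethyl 2-[(1S)-4-methyl-1-(triethylsilyloxy)pent-3-enyl]cycloprop-2-ene-1-carboxylate (both ring epimers) | CC(C)=CC[C@H](O[Si](CC)(CC)CC)C1=CC1C(=O)OCC | intermediate
12 | N-methoxy-N-methyl-2-[(1S)-4-methyl-1-(triethylsilyloxy)pent-3-enyl]cycloprop-2-ene-1-carboxamide (both ring epimers) | CC(C)=CC[C@H](O[Si](CC)(CC)CC)C1=CC1C(=O)N(C)OC | intermediate
13 | 2-bromo-1,4-dimethoxybenzene | COc1ccc(OC)c(Br)c1 | starting material
14 | (2,5-dimethoxyphenyl)magnesium bromide | COc1ccc(OC)c([Mg]Br)c1 | intermediate (not isolated)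
15 | (2,5-dimethoxyphenyl){2-[(1S)-4-methyl-1-(triethylsilyloxy)pent-3-enyl]cycloprop-2-en-1-yl}methanone (both ring epimers) | CC(C)=CC[C@H](O[Si](CC)(CC)CC)C1=CC1C(=O)c1cc(OC)ccc1OC | intermediate
16 | 2-(2,5-dimethoxyphenyl)-4-[(1S)-4-methyl-1-(triethylsilyloxy)pent-3-enyl]furan | CC(C)=CC[C@H](O[Si](CC)(CC)CC)c1coc(-c2cc(OC)ccc2OC)c1 | intermediate
17 | (1S)-1-[5-(2,5-dimethoxyphenyl)furan-3-yl]-4-methylpent-3-en-1-ol | CC(C)=CC[C@H](O)c1coc(-c2cc(OC)ccc2OC)c1 | intermediate
18 | 3-methylbut-2-enoic acid | CC(C)=CC(=O)O | starting material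
19 | (1S)-1-[5-(2,5-dimethoxyphenyl)furan-3-yl]-4-methylpent-3-enyl 3-methylbut-2-enoate | CC(C)=CC[C@H](OC(=O)C=C(C)C)c1coc(-c2cc(OC)ccc2OC)c1 | intermediate
20 | (1S)-1-[5-(3,6-dioxocyclohexa-1,4-dien-1-yl)furan-3-yl]-4-methylpent-3-enyl 3-methylbut-2-enoate | CC(C)=CC[C@H](OC(=O)C=C(C)C)c1coc(C2=CC(=O)C=CC2=O)c1 | target

## Step count and risks

Total step count: 12. Longest linear sequence: 12 steps (1 to 20); compounds 4, 10, 13 and 18 each enter in a single step.

**Step 9 (key step).** Rhodium may insert into the other ring bond and so lead to the 2,5-disubstituted furan, or the rhodium vinylcarbenoid may be captured by the pendant alkene before the oxygen closes the ring. The fallback builds the furan by cross-coupling and sets the stereocenter afterwards. It sets out from 13 and comes back at 17. Furan-3-carbaldehyde is protected in the flask with lithium morpholide, lithiated at C5 with s-BuLi and borylated with 2-isopropoxy-4,4,5,5-tetramethyl-1,3,2-dioxaborolane to give 5-(4,4,5,5-tetramethyl-1,3,2-dioxaborolan-2-yl)furan-3-carbaldehyde F1. Suzuki–Miyaura coupling of 13 with F1 (Pd(dppf)Cl2, K3PO4, dioxane/H2O) should give 5-(2,5-dimethoxyphenyl)furan-3-carbaldehyde F2. Brown allylboration with (−)-B-allyldiisopinocampheylborane (from (+)-α-pinene; Et2O, −78 °C, 2-aminoethanol work-up), the enantiomer that delivers allyl to the Si face of aryl aldehydes, should give (1S)-1-[5-(2,5-dimethoxyphenyl)furan-3-yl]but-3-en-1-ol F3. Cross-metathesis of F3 with 2-methyl-2-butene (second-generation Grubbs catalyst, CH2Cl2, 40 °C) then gives 17.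

**Step 6.** The carbenoid may show poor chemoselectivity and cyclopropanate the electron-rich trisubstituted alkene in competition with the alkyne. The fallback removes the competing alkene instead of tuning the catalyst. It sets out from 9 and comes back at 11. Pyridinium tribromide (CH2Cl2/pyridine, −20 °C) adds bromine to the alkene far faster than to the terminal alkyne and should give triethyl{[(3S)-5,6-dibromo-6-methylhept-1-yn-3-yl]oxy}silane F4. Cyclopropenation of F4 with 10 (Rh2(OAc)4, CH2Cl2, slow addition) gives ethyl 2-[(1S)-3,4-dibromo-4-methyl-1-(triethylsilyloxy)pentyl]cycloprop-2-ene-1-carboxylate F5. Reductive debromination with zinc dust (NH4Cl, THF/EtOH, 0 °C) restores the alkene and gives 11.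

**Step 12.** Electron transfer from the electron-rich aryl-furan π-system may be followed by attack of water on furan C5 and ring opening (over-oxidation) instead of clean demethylation. The fallback replaces the methyl ethers by allyl ethers, so the hydroquinone is unmasked without an oxidant and then oxidised under very mild conditions. It sets out from 12 and comes back at 20.
- Bromohydroquinone is allylated (allyl bromide, K2CO3, acetone) to 2-bromo-1,4-bis(prop-2-enyloxy)benzene F6.
- Bromine–lithium exchange (n-BuLi, THF, −78 °C) gives [2,5-bis(prop-2-enyloxy)phenyl]lithium F7.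
- F7 adds to 12 to give [2,5-bis(prop-2-enyloxy)phenyl]{2-[(1S)-4-methyl-1-(triethylsilyloxy)pent-3-enyl]cycloprop-2-en-1-yl}methanone F8.
- [Rh(CO)2Cl]2 in CH2Cl2 isomerises F8 to 2-[2,5-bis(prop-2-enyloxy)phenyl]-4-[(1S)-4-methyl-1-(triethylsilyloxy)pent-3-enyl]furan F9.
- Bu4NF gives (1S)-1-{5-[2,5-bis(prop-2-enyloxy)phenyl]furan-3-yl}-4-methylpent-3-en-1-ol F10.
- Esterification with 18 (DCC, DMAP) gives (1S)-1-{5-[2,5-bis(prop-2-enyloxy)phenyl]furan-3-yl}-4-methylpent-3-enyl 3-methylbut-2-enoate F11.
- Deallylation with zerovalent palladium (Pd(PPh3)4, morpholine, THF, rt) gives (1S)-1-[5-(2,5-dihydroxyphenyl)furan-3-yl]-4-methylpent-3-enyl 3-methylbut-2-enoate F12.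
- Ag2O (Et2O, MgSO4, rt) oxidises F12 to 20.

## Further compounds

F1 | step 9 | 5-(4,4,5,5-tetramethyl-1,3,2-dioxaborolan-2-yl)furan-3-carbaldehyde | O=Cc1coc(B2OC(C)(C)C(C)(C)O2)c1
F2 | step 9 | 5-(2,5-dimethoxyphenyl)furan-3-carbaldehyde | O=Cc1coc(-c2cc(OC)ccc2OC)c1
F3 | step 9 | (1S)-1-[5-(2,5-dimethoxyphenyl)furan-3-yl]but-3-en-1-ol | C=CC[C@H](O)c1coc(-c2cc(OC)ccc2OC)c1
F4 | step 6 | triethyl{[(3S)-5,6-dibromo-6-methylhept-1-yn-3-yl]oxy}silane | CC(C)(Br)C(Br)C[C@H](O[Si](CC)(CC)CC)C#C
F5 | step 6 | ethyl 2-[(1S)-3,4-dibromo-4-methyl-1-(triethylsilyloxy)pentyl]cycloprop-2-ene-1-carboxylate | CC(C)(Br)C(Br)C[C@H](O[Si](CC)(CC)CC)C1=CC1C(=O)OCC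
F6 | step 12 | 2-bromo-1,4-bis(prop-2-enyloxy)benzene | C=CCOc1ccc(OCC=C)c(Br)c1
F7 | step 12 | [2,5-bis(prop-2-enyloxy)phenyl]lithium | [Li]c1cc(OCC=C)ccc1OCC=C
F8 | step 12 | [2,5-bis(prop-2-enyloxy)phenyl]{2-[(1S)-4-methyl-1-(triethylsilyloxy)pent-3-enyl]cycloprop-2-en-1-yl}methanone | CC(C)=CC[C@H](O[Si](CC)(CC)CC)C1=CC1C(=O)c1cc(OCC=C)ccc1OCC=C
F9 | step 12 | 2-[2,5-bis(prop-2-enyloxy)phenyl]-4-[(1S)-4-methyl-1-(triethylsilyloxy)pent-3-enyl]furan | CC(C)=CC[C@H](O[Si](CC)(CC)CC)c1coc(-c2cc(OCC=C)ccc2OCC=C)c1
F10 | step 12 | (1S)-1-{5-[2,5-bis(prop-2-enyloxy)phenyl]furan-3-yl}-4-methylpent-3-en-1-ol | CC(C)=CC[C@H](O)c1coc(-c2cc(OCC=C)ccc2OCC=C)c1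
F11 | step 12 | (1S)-1-{5-[2,5-bis(prop-2-enyloxy)phenyl]furan-3-yl}-4-methylpent-3-enyl 3-methylbut-2-enoate | CC(C)=CC[C@H](OC(=O)C=C(C)C)c1coc(-c2cc(OCC=C)ccc2OCC=C)c1
F12 | step 12 | (1S)-1-[5-(2,5-dihydroxyphenyl)furan-3-yl]-4-methylpent-3-enyl 3-methylbut-2-enoate | CC(C)=CC[C@H](OC(=O)C=C(C)C)c1coc(-c2cc(O)ccc2O)c1
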